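1. This chemistry was slow: after 80.0 min the delta and gamma runs held 8.3% and 8.0% target.

| flask | starting material | second substrate | solid reagent | free catalyst | remark | time |
|---|---|---|---|---|---|---|
| delta | 0.13 M | 0.26 M | 0.052 M | 2.5 mM | run made earlier |  |
| gamma | 0.13 M | 0.26 M | 0.078 M | 2.5 mM | run made earlier |  |
| beta | 0.13 M | 0.26 M | 0.104 M | 5 mM | run made earlier |  |
| flask | 0.13 M | 0.260 M | 0.104 M | 2.5 mM |  | 1.5 h |

| run | time / min | target / % | starting material / % |
|---|---|---|---|
| delta | 6.00 | 0.6 | 98.6 |
| delta | 10.0 | 0 | 98.1 |
| delta | 15.0 | 0.1 | 98.8 |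
| delta | 25.0 | 1.1 | 96.9 |
| delta | 40.0 | 3.8 | 95.7 |
| delta | 80.0 | 8.3 | 89.8 |
| gamma | 6.00 | 0.6 | 98.1 |
| gamma | 10.0 | 0 | 98.6 |
| gamma | 15.0 | 0.4 | 97.1 |
| gamma | 25.0 | 1.1 | 97.2 |
| gamma | 40.0 | 3.3 | 94.6 |
| gamma | 80.0 | 8.0 | 90.7 |
| beta | 6.00 | 0.1 | 96.8 |
| beta | 10.0 | 0.4 | 96.9 |
| beta | 20.0 | 2.1 | 95.0 |
| beta | 40.0 | 4.6 | 92.2 |
| beta | 80.0 | 12.7 | 84.1 |

(scatter of a reading: 0.5 percentage points)

- given per volume of solution although it is solid: solid reagent
- what was read earlier has a scatter of 0.5 percentage points, one standard deviation
- at the start none of the solid reagent is in solution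
- partner is what solid reagent becomes in solution

1. the target standing at 1.5 h, as a percentage of the starting material charged
2. concentration of partner in solution at 1.5 h, in percent of saturation

2. Those runs had 0.052 M and 0.078 M of solid reagent yet ended alike, so the pace looked zero-order in the solid charged. I therefore let them stand for the flask, which has delta's catalyst. Their mean was 8.15%.

3. I carried the late step: the target added from 80.0 min to 1.5 h at the pace read between 40.0 min and 80.0 min, 1.1 percentage points.

4. From below: 89.8% of the starting material still stood in delta at 80.0 min, so I expected no slackening, which gave 9.30%.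

5. From above: beta, with more catalyst, had a larger step of 2 points. Added to the higher reading, it gave 10.3%, with a scatter of 0.5 points.

6. The forecast gave 9.6%, inside my bracket, with a range of 8.4% to 11.2%, and 95% of saturation (82% to 100%): “The partner in solution is probably close to its solubility limit.”

7. The flask gave 10.4%, above my upper bound by 0.100 points, and 34.4% of saturation.

    starting material + free catalyst ⇌ catalyst intermediate A (K = 554 M⁻¹, k = 12.7 M⁻¹ min⁻¹)
    partner + catalyst intermediate A → free catalyst + target (k = 5.19 M⁻¹ min⁻¹)
    second substrate + free catalyst ⇌ catalyst intermediate B (K = 150 M⁻¹, k = 3.41 M⁻¹ min⁻¹)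
    partner + catalyst intermediate B → free catalyst + second product (k = 106 M⁻¹ min⁻¹)
    solid reagent ⇌ partner, rate k5*(cs5 - [partner]) while solid is left; crystals form when [partner] > cs5 (solubility = 0.0540 M, k = 0.0116 min⁻¹)

8. In the flask, partner was made 1.68 times faster than used up, each step taken net, at 0.671 h, but 1.11 times at 1.50 h. It stood at 0.0186 M then, below the saturation level of 0.054 M. The flask's last stretch, from 80.0 min to 1.5 h, added 1.6 points, more than the late step. Beta's step over the late step, 1.76, a reading from runs that differed in solid reagent as well, taken as the factor per doubling of catalyst, gave 3.36% for the neighbour flask with a quarter of the catalyst, and that neighbour stood at 3.64%.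

The earlier runs and the new flask are simulated for substances that don't exist.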